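The single carbocycle, the cyclohexane ring C1–C6 of the quinic acid core, is disconnected between C3 and C4, the two neighbouring oxygenated carbons whose oxygens are cis to each other and trans to O5. A SmI2 pinacol coupling of an acyclic 1,6-dialdehyde makes the C3–C4 bond, closes the ring and sets both carbinol centres in one operation, steered by the C5 silyloxy group. The precursor is a methyl pentanoate carrying the quaternary C1 (silyloxy, CH2CHO arm) and a 4-silyloxy-5-oxo terminus, built from a glutamic-acid-derived lactone that fixes C5 and controls C1; the two cinnamoyl esters are then placed on O3 and O4 of the derived 1,5-lactone.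

Key step: step 9

Remark: quinic acid numbering (C1 = carboxyl-bearing carbon) is used for all cyclohexane compounds, and lactone 1 is assumed to be purchasable as the (R)-chiron of the D-glutamic acid series (otherwise one step from commercial (R)-5-(hydroxymethyl)dihydrofuran-2(3H)-one and trityl chloride).
Abbreviations: TBS = tert-butyldimethylsilyl, TES = triethylsilyl, Tr = trityl (triphenylmethyl); "1,5-quinide" = 1,5-lactone of (−)-quinic acid, (1S,3R,4R,5R)-1,3,4-trihydroxy-6-oxabicyclo[3.2.1]octan-7-one.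

Step 1
Reactants: 1 (5R)-5-[(trityloxy)methyl]dihydrofuran-2(3H)-one
Product: 3 (3S,5R)-3-allyl-5-[(trityloxy)methyl]dihydrofuran-2(3H)-one, via lithium enolate 2 (not isolated)
Conditions: LiN(iPr)2, THF, −78 °C; allyl bromide, −78 to −40 °C
Reagents that add atoms: allyl bromide C=CCBr
Why: Kinetic lithium enolate alkylation of a γ-butyrolactone, in which the bulky trityloxymethyl group shields its own face so that allyl should enter trans, although this centre is re-formed in step 2 and its ratio is immaterial.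

Step 2
Reactants: 3 (3S,5R)-3-allyl-5-[(trityloxy)methyl]dihydrofuran-2(3H)-one
Product: 5 (3S,5R)-3-allyl-3-hydroxy-5-[(trityloxy)methyl]dihydrofuran-2(3H)-one, via potassium enolate 4 (not isolated)
Conditions: KN(SiMe3)2, THF, −78 °C; (±)-trans-2-(phenylsulfonyl)-3-phenyloxaziridine, −78 °C; AcOH quench
Reagents that add atoms: 2-(phenylsulfonyl)-3-phenyloxaziridine O=S(=O)(N1OC1c1ccccc1)c1ccccc1
Why: Davis oxaziridine hydroxylation of the tetrasubstituted lactone enolate, in which the electrophilic oxygen should be delivered to the face opposite the trityloxymethyl group (1,3-induction in the flat five-membered enolate), setting the quaternary carbinol (future C1) with O trans and allyl cis to the C5 side chain.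

Step 3
Reactants: 5 (3S,5R)-3-allyl-3-hydroxy-5-[(trityloxy)methyl]dihydrofuran-2(3H)-one
Product: 6 (3S,5R)-3-allyl-3-[(tert-butyldimethylsilyl)oxy]-5-[(trityloxy)methyl]dihydrofuran-2(3H)-one
Conditions: TBSOTf, 2,6-lutidine, CH2Cl2, 0 °C to rt
Reagents that add atoms: tert-butyldimethylsilyl triflate CC(C)(C)[Si](C)(C)OS(=O)(=O)C(F)(F)F
Why: Silyl triflate silylation of a hindered tertiary alcohol under 2,6-lutidine buffering, which leaves the lactone, the alkene and the trityl ether alone and touches no stereocentre.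

Step 4
Reactants: 6 (3S,5R)-3-allyl-3-[(tert-butyldimethylsilyl)oxy]-5-[(trityloxy)methyl]dihydrofuran-2(3H)-one
Product: 9 (2S,4R)-2-allyl-2,4-bis[(tert-butyldimethylsilyl)oxy]-5-(trityloxy)pentanoic acid, via lithium hydroxy carboxylate 7 (not isolated), via silyl ester 8 (not isolated)
Conditions: LiOH·H2O, THF/H2O, rt to 40 °C; evaporate, toluene azeotrope; TBSCl, imidazole, DMF, rt to 40 °C; K2CO3, MeOH/THF/H2O, rt; 1 M HCl to pH 4, 0 °C
Reagents that add atoms: lithium hydroxide [Li+].[OH-]; tert-butyldimethylsilyl chloride CC(C)(C)[Si](C)(C)Cl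
Why: Lactone saponification gives a carboxylate that cannot re-close, the released γ-hydroxyl (future O5) is then silylated under Corey conditions and the co-formed silyl ester is cleaved by carbonate methanolysis, so the hydroxy acid never meets acid with its hydroxyl free and both stereocentres stay untouched.

Step 5
Reactants: 9 (2S,4R)-2-allyl-2,4-bis[(tert-butyldimethylsilyl)oxy]-5-(trityloxy)pentanoic acid
Product: 10 methyl (2S,4R)-2-allyl-2,4-bis[(tert-butyldimethylsilyl)oxy]-5-(trityloxy)pentanoate
Conditions: MeI, K2CO3, DMF, rt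
Reagents that add atoms: iodomethane CI
Why: SN2 O-methylation of the potassium carboxylate, which works even for an α-quaternary acid and is neutral toward the silyl and trityl ethers.

Step 6
Reactants: 10 methyl (2S,4R)-2-allyl-2,4-bis[(tert-butyldimethylsilyl)oxy]-5-(trityloxy)pentanoate
Product: 11 methyl (2S,4R)-2-allyl-2,4-bis[(tert-butyldimethylsilyl)oxy]-5-hydroxypentanoate
Conditions: HCO2H/Et2O (1:1), rt, short contact; aq. NaHCO3
Reagents that add atoms: none
Why: Acid-induced SN1 cleavage of the trityl ether (stabilised trityl cation) is far faster than protonolysis of hindered secondary or tertiary TBS ethers, so brief formic acid treatment should unmask only the primary alcohol.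

Step 7
Reactants: 11 methyl (2S,4R)-2-allyl-2,4-bis[(tert-butyldimethylsilyl)oxy]-5-hydroxypentanoate
Product: 12 methyl (2S,4R)-2-allyl-2,4-bis[(tert-butyldimethylsilyl)oxy]-5-oxopentanoate
Conditions: Dess–Martin periodinane, NaHCO3, CH2Cl2, 0 °C to rt
Reagents that add atoms: none
Why: Dess–Martin oxidation under bicarbonate buffering stops at the aldehyde and is mild enough not to epimerise the α-silyloxy centre or move the silyl group.

Step 8
Reactants: 12 methyl (2S,4R)-2-allyl-2,4-bis[(tert-butyldimethylsilyl)oxy]-5-oxopentanoate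
Product: 14 methyl (2R,4R)-2,4-bis[(tert-butyldimethylsilyl)oxy]-5-oxo-2-(2-oxoethyl)pentanoate, via ozonide 13 (not isolated)
Conditions: O3, CH2Cl2, −78 °C; PPh3, −78 °C to rt; used at once
Reagents that add atoms: ozone [O-][O+]=O
Why: Ozonolysis with reductive phosphine work-up cleaves the terminal alkene to the C3 aldehyde, while silyl ethers, ester and the existing aldehyde are inert to ozone at −78 °C.

Step 9
Reactants: 14 methyl (2R,4R)-2,4-bis[(tert-butyldimethylsilyl)oxy]-5-oxo-2-(2-oxoethyl)pentanoate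
Product: 15 methyl 1,5-bis-O-(tert-butyldimethylsilyl)quinate
Conditions: SmI2 (3 equiv, 0.1 M in THF), t-BuOH (3 equiv), THF, −78 to −20 °C, slow addition of 14 (final ca. 0.01 M); sat. aq. NaHCO3
Reagents that add atoms: none
Why: SmI2 transfers one electron to an aldehyde to give a samarium ketyl whose carbon adds to the second, samarium-coordinated aldehyde carbon, and a second electron plus protonation by tert-butanol give the diol, so C3 and C4, both electrophilic in 14, become joined. The closest known reaction is the SmI2 pinacol cyclisation of α-alkoxy 1,6-dialdehydes (hexodialdose derivatives) to cis-cyclohexane-1,2-diols in cyclitol synthesis, so this is known chemistry on a new substrate. The cyclohexane ring C1–C6 closes by a formal 6-exo-trig attack of the ketyl carbon on the carbonyl carbon through a chair-like transition state. The cis relationship of the C3 and C4 oxygens is fixed by one trivalent samarium bridging both oxygens while the bond forms, and the C4 oxygen should end up trans to O5 because the bulky, non-chelating C5 silyloxy group turns away from the neighbouring samarium-bound oxygen to minimise dipole and steric repulsion; C1 and C5 are not epimerisable here. The step needs this facial selectivity and also chemoselectivity for coupling over β-elimination of O5 and over ester reduction: the silyl ether is a poor leaving group, aldehydes are reduced far faster than an ester by SmI2 without HMPA, and slow addition at high dilution and low temperature suppresses intermolecular coupling. A samarium-alkoxide-induced silyl shift from O5 to O4 would be harmless, because step 10 removes the secondary silyl group wherever it sits.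

Step 10
Reactants: 15 methyl 1,5-bis-O-(tert-butyldimethylsilyl)quinate
Product: 17 1-O-(tert-butyldimethylsilyl)-1,5-quinide, via methyl 1-O-TBS-quinate 16 (not isolated)
Conditions: TsOH·H2O (0.2 equiv), MeOH, 0 °C to rt; solvent swap to toluene, 110 °C, Dean–Stark
Reagents that add atoms: none
Why: Acid-catalysed methanolysis removes the secondary silyl ether much faster than the tertiary one, and acid-catalysed transesterification driven by distilling out methanol then closes the bicyclic γ-lactone from O5, the only hydroxyl cis to the ester, with no stereocentre changing.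

Step 11
Reactants: 18 caffeic acid
Product: 19 (E)-3-(3,4-diacetoxyphenyl)prop-2-enoic acid
Conditions: Ac2O, pyridine, DMAP (cat.), 0 °C to rt; H2O; aq. HCl
Reagents that add atoms: acetic anhydride CC(=O)OC(C)=O
Why: Base-catalysed acetylation of both phenols with acetic anhydride (the mixed anhydride at the carboxyl group is hydrolysed on aqueous work-up), leaving the E-alkene untouched.

Step 12
Reactants: 17 1-O-(tert-butyldimethylsilyl)-1,5-quinide; 19 (E)-3-(3,4-diacetoxyphenyl)prop-2-enoic acid
Product: 21 3-O-[(E)-3,4-diacetoxycinnamoyl]-1-O-(tert-butyldimethylsilyl)-1,5-quinide, via 3,4-diacetoxycinnamoyl chloride 20 (not isolated)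
Conditions: 19, (COCl)2, DMF (cat.), CH2Cl2, 0 °C to rt, evaporate; then 17, pyridine, DMAP (0.1 equiv), CH2Cl2, −20 to 0 °C (1.05 equiv of 20)
Reagents that add atoms: none
Why: Acid chloride formation (oxalyl chloride, Vilsmeier catalysis) and pyridine-mediated acylation: in the rigid lactone chair O3–H is equatorial and open whereas O4–H is axial and flanked by the lactone bridge, so one equivalent of acyl chloride at low temperature should esterify O3 selectively, as in the known equatorial-selective derivatisation of 1,5-quinide.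

Step 13
Reactants: 22 p-coumaric acid
Product: 23 (E)-3-(4-acetoxyphenyl)prop-2-enoic acid
Conditions: Ac2O, pyridine, DMAP (cat.), 0 °C to rt; H2O; aq. HCl
Reagents that add atoms: acetic anhydride CC(=O)OC(C)=O
Why: Base-catalysed phenol acetylation with acetic anhydride, with hydrolysis of the mixed anhydride on work-up and no effect on the E-alkene.

Step 14
Reactants: 21 3-O-[(E)-3,4-diacetoxycinnamoyl]-1-O-(tert-butyldimethylsilyl)-1,5-quinide; 23 (E)-3-(4-acetoxyphenyl)prop-2-enoic acid
Product: 25 3-O-[(E)-3,4-diacetoxycinnamoyl]-4-O-[(E)-4-acetoxycinnamoyl]-1-O-(tert-butyldimethylsilyl)-1,5-quinide, via 4-acetoxycinnamoyl chloride 24 (not isolated)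
Conditions: 23, (COCl)2, DMF (cat.), CH2Cl2, 0 °C to rt, evaporate; then 21, pyridine, DMAP (1 equiv), CH2Cl2, 0 °C to rt (2 equiv of 24)
Reagents that add atoms: none
Why: DMAP-catalysed acylation of the remaining axial secondary hydroxyl with an excess of acid chloride; O1 is capped as the tertiary silyl ether so no third ester can form, and the weakly basic pyridine medium disfavours acyl migration.

Step 15
Reactants: 25 3-O-[(E)-3,4-diacetoxycinnamoyl]-4-O-[(E)-4-acetoxycinnamoyl]-1-O-(tert-butyldimethylsilyl)-1,5-quinide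
Product: 26 3-O-[(E)-3,4-diacetoxycinnamoyl]-4-O-[(E)-4-acetoxycinnamoyl]-1,5-quinide
Conditions: HF·pyridine, pyridine, THF, 0 °C to rt
Reagents that add atoms: none
Why: Fluoride-driven Si–O cleavage with HF·pyridine, a mildly acidic reagent, removes the tertiary silyl ether, whereas aryl acetates, cinnamate esters and the lactone, which are base-labile but acid-tolerant, should stay intact.

Step 16
Reactants: 26 3-O-[(E)-3,4-diacetoxycinnamoyl]-4-O-[(E)-4-acetoxycinnamoyl]-1,5-quinide
Product: 27 3-O-[(E)-caffeoyl]-4-O-[(E)-p-coumaroyl]quinic acid (CNP0077575.1)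
Conditions: 2 M aq. HCl/THF (1:3), rt
Reagents that add atoms: water O
Why: Acid-catalysed hydrolysis cleaves the three phenolic acetates and opens the strained bicyclic lactone to the C1 acid and O5–H, while the two secondary cinnamate esters hydrolyse much more slowly and acyl migration, a base-catalysed process, is suppressed at low pH, with no stereocentre touched.

Compound list
1 | (5R)-5-[(trityloxy)methyl]dihydrofuran-2(3H)-one | O=C1CC[C@H](COC(c2ccccc2)(c2ccccc2)c2ccccc2)O1 | starting material
2 | lithium enolate of 1 | [Li+].[O-]C1=CC[C@H](COC(c2ccccc2)(c2ccccc2)c2ccccc2)O1 | intermediate (not isolated)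
3 | (3S,5R)-3-allyl-5-[(trityloxy)methyl]dihydrofuran-2(3H)-one | C=CC[C@@H]1C(=O)O[C@@H](COC(c2ccccc2)(c2ccccc2)c2ccccc2)C1 | intermediate
4 | potassium enolate of 3 | C=CCC1=C([O-])O[C@@H](COC(c2ccccc2)(c2ccccc2)c2ccccc2)C1.[K+] | intermediate (not isolated)
5 | (3S,5R)-3-allyl-3-hydroxy-5-[(trityloxy)methyl]dihydrofuran-2(3H)-one | C=CC[C@@]1(O)C(=O)O[C@@H](COC(c2ccccc2)(c2ccccc2)c2ccccc2)C1 | intermediate
6 | (3S,5R)-3-allyl-3-[(tert-butyldimethylsilyl)oxy]-5-[(trityloxy)methyl]dihydrofuran-2(3H)-one | C=CC[C@@]1(O[Si](C)(C)C(C)(C)C)C(=O)O[C@@H](COC(c2ccccc2)(c2ccccc2)c2ccccc2)C1 | intermediate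
7 | lithium (2S,4R)-2-allyl-2-[(tert-butyldimethylsilyl)oxy]-4-hydroxy-5-(trityloxy)pentanoate | C=CC[C@@](O[Si](C)(C)C(C)(C)C)(C(=O)[O-])C[C@@H](O)COC(c1ccccc1)(c1ccccc1)c1ccccc1.[Li+] | intermediate (not isolated)
8 | tert-butyldimethylsilyl (2S,4R)-2-allyl-2,4-bis[(tert-butyldimethylsilyl)oxy]-5-(trityloxy)pentanoate | C=CC[C@@](O[Si](C)(C)C(C)(C)C)(C(=O)O[Si](C)(C)C(C)(C)C)C[C@@H](O[Si](C)(C)C(C)(C)C)COC(c1ccccc1)(c1ccccc1)c1ccccc1 | intermediate (not isolated)
9 | (2S,4R)-2-allyl-2,4-bis[(tert-butyldimethylsilyl)oxy]-5-(trityloxy)pentanoic acid | C=CC[C@@](O[Si](C)(C)C(C)(C)C)(C(=O)O)C[C@@H](O[Si](C)(C)C(C)(C)C)COC(c1ccccc1)(c1ccccc1)c1ccccc1 | intermediate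
10 | methyl (2S,4R)-2-allyl-2,4-bis[(tert-butyldimethylsilyl)oxy]-5-(trityloxy)pentanoate | C=CC[C@@](O[Si](C)(C)C(C)(C)C)(C(=O)OC)C[C@@H](O[Si](C)(C)C(C)(C)C)COC(c1ccccc1)(c1ccccc1)c1ccccc1 | intermediate
11 | methyl (2S,4R)-2-allyl-2,4-bis[(tert-butyldimethylsilyl)oxy]-5-hydroxypentanoate | C=CC[C@@](O[Si](C)(C)C(C)(C)C)(C(=O)OC)C[C@@H](O[Si](C)(C)C(C)(C)C)CO | intermediate
12 | methyl (2S,4R)-2-allyl-2,4-bis[(tert-butyldimethylsilyl)oxy]-5-oxopentanoate | C=CC[C@@](O[Si](C)(C)C(C)(C)C)(C(=O)OC)C[C@@H](O[Si](C)(C)C(C)(C)C)C=O | intermediate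
13 | ozonide (1,2,4-trioxolane) of 12 at the allyl alkene, both ring epimers | O1OCOC1C[C@@](O[Si](C)(C)C(C)(C)C)(C(=O)OC)C[C@@H](O[Si](C)(C)C(C)(C)C)C=O | intermediate (not isolated)
14 | methyl (2R,4R)-2,4-bis[(tert-butyldimethylsilyl)oxy]-5-oxo-2-(2-oxoethyl)pentanoate | O=CC[C@@](O[Si](C)(C)C(C)(C)C)(C(=O)OC)C[C@@H](O[Si](C)(C)C(C)(C)C)C=O | intermediate (key-step precursor)
15 | methyl 1,5-bis-O-(tert-butyldimethylsilyl)quinate | CC(C)(C)[Si](C)(C)O[C@@]1(C(=O)OC)C[C@@H](O)[C@@H](O)[C@H](O[Si](C)(C)C(C)(C)C)C1 | intermediate (key-step product)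
16 | methyl 1-O-(tert-butyldimethylsilyl)quinate | CC(C)(C)[Si](C)(C)O[C@@]1(C(=O)OC)C[C@@H](O)[C@@H](O)[C@H](O)C1 | intermediate (not isolated)
17 | 1-O-(tert-butyldimethylsilyl)-1,5-quinide (3-OH equatorial, 4-OH axial) | CC(C)(C)[Si](C)(C)O[C@@]12C[C@@H](O)[C@@H](O)[C@@H](C1)OC2=O | intermediate
18 | caffeic acid | OC(=O)/C=C/c1ccc(O)c(O)c1 | starting material
19 | (E)-3-(3,4-diacetoxyphenyl)prop-2-enoic acid | CC(=O)Oc1ccc(/C=C/C(=O)O)cc1OC(C)=O | intermediate
20 | (E)-3,4-diacetoxycinnamoyl chloride | CC(=O)Oc1ccc(/C=C/C(=O)Cl)cc1OC(C)=O | intermediate (not isolated)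
21 | 3-O-[(E)-3,4-diacetoxycinnamoyl]-1-O-(tert-butyldimethylsilyl)-1,5-quinide | CC(C)(C)[Si](C)(C)O[C@@]12C[C@@H](OC(=O)/C=C/c3ccc(OC(C)=O)c(OC(C)=O)c3)[C@@H](O)[C@@H](C1)OC2=O | intermediate
22 | p-coumaric acid | OC(=O)/C=C/c1ccc(O)cc1 | starting material
23 | (E)-3-(4-acetoxyphenyl)prop-2-enoic acid | CC(=O)Oc1ccc(/C=C/C(=O)O)cc1 | intermediate
24 | (E)-4-acetoxycinnamoyl chloride | CC(=O)Oc1ccc(/C=C/C(=O)Cl)cc1 | intermediate (not isolated)
25 | 3-O-[(E)-3,4-diacetoxycinnamoyl]-4-O-[(E)-4-acetoxycinnamoyl]-1-O-(tert-butyldimethylsilyl)-1,5-quinide | CC(C)(C)[Si](C)(C)O[C@@]12C[C@@H](OC(=O)/C=C/c3ccc(OC(C)=O)c(OC(C)=O)c3)[C@@H](OC(=O)/C=C/c3ccc(OC(C)=O)cc3)[C@@H](C1)OC2=O | intermediate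
26 | 3-O-[(E)-3,4-diacetoxycinnamoyl]-4-O-[(E)-4-acetoxycinnamoyl]-1,5-quinide | O[C@@]12C[C@@H](OC(=O)/C=C/c3ccc(OC(C)=O)c(OC(C)=O)c3)[C@@H](OC(=O)/C=C/c3ccc(OC(C)=O)cc3)[C@@H](C1)OC2=O | intermediate
27 | 3-O-[(E)-caffeoyl]-4-O-[(E)-p-coumaroyl]quinic acid (CNP0077575.1) | O=C(/C=C/c1ccc(O)cc1)O[C@H]1[C@H](O)C[C@](O)(C(=O)O)C[C@H]1OC(=O)/C=C/c1ccc(O)c(O)c1 | target

Total step count: 16. Longest linear sequence: 14 steps (steps 1–10, 12, 14, 15, 16); steps 11 and 13 are one-step side branches.

Steps most likely to fail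

Step 9. The samarium-bridged closure may select the wrong face (cis-diol on the O5 face, or a trans-diol), because in the chair that leads to 15 the forming C3–O bond sits syn-axial to the bulky O1 silyl ether; β-elimination of the C5 silyloxy group from the C4 ketyl or simple reduction of an aldehyde may also compete. The fallback sets out from compound 12. Wittig methylenation (Ph3P=CH2 from Ph3PCH3Br and KN(SiMe3)2, THF, −78 to 0 °C) should give methyl (2S,4R)-2-allyl-2,4-bis[(tert-butyldimethylsilyl)oxy]hex-5-enoate F1. Ring-closing metathesis (second-generation Grubbs catalyst RuCl2(=CHPh)(H2IMes)(PCy3), CH2Cl2, 40 °C) then makes the same C3–C4 connection as an alkene, methyl (1S,5R)-1,5-bis[(tert-butyldimethylsilyl)oxy]cyclohex-3-ene-1-carboxylate F2. Dihydroxylation (OsO4 cat., N-methylmorpholine N-oxide, acetone/H2O), expected anti to the allylic C5 silyloxy group by Kishi's rule, comes back to the route at compound 15.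

Step 12. Regiocontrol between O3–H and O4–H may be lost through over-acylation or acyl shift to O4. The fallback sets out from compound 17 and reverses the order of ester introduction with a temporary silyl group. Equatorial-selective silylation (TESCl, imidazole, DMF, −20 °C) should give 1-O-TBS-3-O-TES-1,5-quinide F3. Acylation of the axial O4–H with chloride 24 (DMAP, pyridine, CH2Cl2) gives 4-O-[(E)-4-acetoxycinnamoyl]-1-O-TBS-3-O-TES-1,5-quinide F4. Buffered HF·pyridine at 0 °C removes only the secondary TES group to give 4-O-[(E)-4-acetoxycinnamoyl]-1-O-TBS-1,5-quinide F5. Prompt acylation of O3–H with chloride 20 (pyridine, CH2Cl2, −20 °C) comes back to the route at compound 25.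

Step 10. The tertiary O1 silyl ether may be lost, or the lactone closure may stay incomplete, under the acidic one-pot conditions. The fallback sets out from compound 15 and gives up O1 protection. Bu4NF (THF, rt) removes both silyl groups to give methyl quinate F6. Acid-catalysed lactonisation (TsOH, toluene/DMF, reflux, Dean–Stark) gives 1,5-quinide F7. Low-temperature acylation of the equatorial O3–H with chloride 20 (pyridine, CH2Cl2) gives 3-O-[(E)-3,4-diacetoxycinnamoyl]-1,5-quinide F8. Acylation of O4–H with chloride 24 (controlled stoichiometry, pyridine, DMAP cat.) comes back to the route at compound 26, so step 15 is not needed.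

Further compounds
F1 | step 9 | methyl (2S,4R)-2-allyl-2,4-bis[(tert-butyldimethylsilyl)oxy]hex-5-enoate | C=CC[C@@](O[Si](C)(C)C(C)(C)C)(C(=O)OC)C[C@@H](O[Si](C)(C)C(C)(C)C)C=C
F2 | step 9 | methyl (1S,5R)-1,5-bis[(tert-butyldimethylsilyl)oxy]cyclohex-3-ene-1-carboxylate | CC(C)(C)[Si](C)(C)O[C@@]1(C(=O)OC)CC=C[C@H](O[Si](C)(C)C(C)(C)C)C1
F3 | step 12 | 1-O-(tert-butyldimethylsilyl)-3-O-(triethylsilyl)-1,5-quinide | CC(C)(C)[Si](C)(C)O[C@@]12C[C@@H](O[Si](CC)(CC)CC)[C@@H](O)[C@@H](C1)OC2=O
F4 | step 12 | 4-O-[(E)-4-acetoxycinnamoyl]-1-O-(tert-butyldimethylsilyl)-3-O-(triethylsilyl)-1,5-quinide | CC(C)(C)[Si](C)(C)O[C@@]12C[C@@H](O[Si](CC)(CC)CC)[C@@H](OC(=O)/C=C/c3ccc(OC(C)=O)cc3)[C@@H](C1)OC2=O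
F5 | step 12 | 4-O-[(E)-4-acetoxycinnamoyl]-1-O-(tert-butyldimethylsilyl)-1,5-quinide | CC(C)(C)[Si](C)(C)O[C@@]12C[C@@H](O)[C@@H](OC(=O)/C=C/c3ccc(OC(C)=O)cc3)[C@@H](C1)OC2=O
F6 | step 10 | methyl quinate | O[C@@]1(C(=O)OC)C[C@@H](O)[C@@H](O)[C@H](O)C1
F7 | step 10 | 1,5-quinide | O[C@@]12C[C@@H](O)[C@@H](O)[C@@H](C1)OC2=O
F8 | step 10 | 3-O-[(E)-3,4-diacetoxycinnamoyl]-1,5-quinide | O[C@@]12C[C@@H](OC(=O)/C=C/c3ccc(OC(C)=O)c(OC(C)=O)c3)[C@@H](O)[C@@H](C1)OC2=O
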